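**Retrosynthetic overview**
1. The target comes from lipase-selective acetylation of the primary C11–OH of the 7,8,11-triol, which in turn comes from global desilylation of the acylal.
2. The dihydropyran is closed last. The C1/C3 diol is oxidised to the 1,5-dialdehyde, which cyclises to the enol-lactol and is trapped as the C1 isovalerate. C1 is carried as Si–CH2 (a masked CH2OH, unmasked by Tamao–Fleming oxidation) and C3 as an exocyclic =CH2 (converted by hydroboration).
3. The cyclopentene is built first from a 4-silyloxycyclopentenone relay: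
   - trans cuprate addition sets C9;
   - enolate oxygenation, then α′-hydroxymethylation, sets the quaternary C8 trans to C9;
   - a second cuprate addition plus Saegusa–Ito oxidation installs the C4 unit and C5=C6;
   - a CBS reduction sets C7.
4. The first stereocentre comes from CBS desymmetrisation of cyclopent-4-ene-1,3-dione. The cyclopentene forms in steps 1–13 and the dihydropyran in steps 14–15.

Assumption: acylation of the lactol gives the anomer shown (OiVal cis to H-9), by convex-face attack and the anomeric effect, and any minor anomer is removed chromatographically.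
Face convention: the cyclopentane is drawn with C5→C9 anticlockwise. β is the top face, carrying C10 and 7-OH. α is the bottom face, carrying C1 on C9 and the C8–O.

---

**Step 1**
Reactants: 1 cyclopent-4-ene-1,3-dione
Product: 2 (4R)-4-hydroxycyclopent-2-en-1-one
Conditions: (S)-Me-CBS (10 mol %), catecholborane (0.55 equiv), PhMe, −78 °C; aq. NH4Cl; crude used at once
Reagents that add atoms: none
Why: Corey–Bakshi–Shibata desymmetrisation reduces one of the two homotopic carbonyls through the oxazaborolidine-bound borane, setting the first stereocentre as (R), and substoichiometric borane prevents over-reduction.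

**Step 2**
Reactants: 2
Product: 3 (4R)-4-(tert-butyldimethylsilyloxy)cyclopent-2-en-1-one
Conditions: TBSCl, imidazole, DMF, 0 → 23 °C
Reagents that add atoms: tert-butyldimethylsilyl chloride, CC(C)(C)[Si](C)(C)Cl
Why: Silylation protects the dimerisation-prone hydroxy-enone and gives the bulky γ-OTBS that directs the next addition, with no change at the stereocentre.

**Step 3**
Reactants: 3; 4 chloromethyl(isopropoxy)dimethylsilane (converted in situ to its Grignard reagent with Mg)
Product: 5 (3R,4R)-4-(TBSO)-2-hydroxy-3-{[isopropoxy(dimethyl)silyl]methyl}cyclopentan-1-one (3,4-trans; C2 epimeric mixture)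
Conditions: 4, Mg, THF; then CuBr·SMe2 (10 mol %), 3, THF, −78 °C; then (±)-Davis oxaziridine, −78 → −40 °C
Reagents that add atoms: (isopropoxydimethylsilyl)methylmagnesium chloride, CC(C)O[Si](C)(C)C[Mg]Cl; 2-(phenylsulfonyl)-3-phenyloxaziridine, O=S(=O)(c1ccccc1)N1OC1c1ccccc1
Why: Cu-catalysed conjugate addition of this hydroxymethyl-anion equivalent occurs trans to the γ-OTBS, so the nucleophile ends on the α face of the new C9 centre. The regiodefined Mg enolate (C7=C8) is then oxygenated by the Davis reagent, and the C8 configuration is irrelevant because step 6 erases it.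

**Step 4**
Reactants: 5
Product: 6 2-O-triethylsilyl ether of 5 (3S,4R, 3,4-trans; C2 epimeric mixture)
Conditions: TESCl, imidazole, DMF, 0 → 23 °C
Reagents that add atoms: triethylsilyl chloride, CC[Si](Cl)(CC)CC
Why: Silylation masks the α-hydroxyl, which would otherwise isomerise as an α-ketol under the base of step 5.

**Step 5**
Reactants: 6
Product: 7 (4S)-4-{[isopropoxy(dimethyl)silyl]methyl}-5-(triethylsilyloxy)cyclopent-2-en-1-one (C5 epimeric mixture)
Conditions: DBU, CH2Cl2, 0 °C, 30 min
Reagents that add atoms: none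
Why: E1cB elimination of the β-silyloxy ketone (TBSOH loss) creates the C5=C6 enone, which blocks C6 so that C8 is the only enolisable α-carbon, and C9 is untouched.

**Step 6**
Reactants: 7
Product: 8 (4S,5R)-5-(hydroxymethyl)-4-{[isopropoxy(dimethyl)silyl]methyl}-5-(triethylsilyloxy)cyclopent-2-en-1-one
Conditions: LDA, THF, −78 °C; then monomeric CH2O, THF, −78 °C; AcOH quench at −78 °C
Reagents that add atoms: formaldehyde, C=O
Why: In this aldol hydroxymethylation, formaldehyde adds to the planar kinetic α′-enolate anti to the C9 substituent. C10 therefore enters on the β face and the OTES is pushed to α, giving the target's quaternary C8 (O cis to C1, C10 trans to C1), and the cold quench avoids O→O silyl migration.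

**Step 7**
Reactants: 8
Product: 9 (4S,5R)-5-[(3-methylbutanoyloxy)methyl]-4-{[isopropoxy(dimethyl)silyl]methyl}-5-(triethylsilyloxy)cyclopent-2-en-1-one
Conditions: iPrCH2COCl, pyridine, DMAP (cat.), CH2Cl2, 0 → 23 °C
Reagents that add atoms: isovaleryl chloride, CC(C)CC(=O)Cl
Why: DMAP-catalysed acylation of the primary C10–OH installs the C10 isovalerate. The β-acyloxy ketone cannot eliminate because C8 is quaternary.

**Step 8**
Reactants: 9; 10 2-bromo-3-(tert-butyldimethylsilyloxy)prop-1-ene (converted in situ to its Grignard reagent with Mg)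
Product: 11 silyl enol ether (C6=C7–OSiMe3) of the C5-substituted cyclopentanone: 5-[1-(TBSO-methyl)vinyl], 8α-OTES, 8β-CH2OiVal, 9α-CH2Si(Me)2OiPr (C5 configuration undefined)
Conditions: 10, Mg, THF; then CuBr·SMe2 (20 mol %), 9, TMSCl, DMPU, THF, −78 → −40 °C
Reagents that add atoms: 2-(TBSOCH2)vinylmagnesium bromide, C=C([Mg]Br)CO[Si](C)(C)C(C)(C)C; chlorotrimethylsilane, C[Si](C)(C)Cl
Why: Cu-catalysed 1,4-addition puts the C4 unit on the β-carbon C5, and in-situ TMSCl trapping gives the regiodefined C6=C7 enol ether. The C5 configuration is irrelevant because it is destroyed in step 9.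

**Step 9**
Reactants: 11
Product: 12 dienone, 5-[1-(TBSO-methyl)vinyl]-cyclopent-5-en-7-one bearing 8α-OTES, 8β-CH2OiVal and 9α-CH2Si(Me)2OiPr
Conditions: Pd(OAc)2 (30 mol %), p-benzoquinone (1.2 equiv), MeCN, 23 °C
Reagents that add atoms: none
Why: Saegusa–Ito oxidation (Pd-enolate, then β-hydride elimination toward C5–H) restores the C5=C6 enone, now carrying the C4 unit, and leaves C9 unchanged.

**Step 10**
Reactants: 12
Product: 13 7β-alcohol: (7S)-allylic alcohol with 8α-OTES, 8β-CH2OiVal, 9α-CH2Si(Me)2OiPr and 5-[1-(TBSO-methyl)vinyl]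
Conditions: (R)-Me-CBS (30 mol %), catecholborane (2 equiv), PhMe, −78 → −40 °C
Reagents that add atoms: none
Why: CBS reduction is catalyst-controlled and differentiates the quaternary C8 from the sp2 C6. The (R)-catalyst is chosen to deliver hydride from the α face and so set 7β-OH, overriding the substrate's own preference for β-face attack.

**Step 11**
Reactants: 13
Product: 14 7β-O-triethylsilyl ether of 13
Conditions: TESOTf, 2,6-lutidine, CH2Cl2, −78 °C
Reagents that add atoms: triethylsilyl triflate, CC[Si](CC)(CC)OS(=O)(=O)C(F)(F)F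
Why: Silylation protects the allylic alcohol so it survives the hydroboration and the later oxidation.

**Step 12**
Reactants: 14
Product: 15 hydroboration product: C4 bears CH(CH2OTBS)(CH2OH) (C4 epimeric mixture); otherwise as 14
Conditions: 9-BBN, THF, 0 → 23 °C; then NaBO3·4H2O, THF/H2O, 23 °C
Reagents that add atoms: hydrogen peroxide (released from perborate), OO
Why: Hydroboration–oxidation is anti-Markovnikov and selective for the terminal CH2 of the 1,1-disubstituted diene terminus. It creates the C3–OH, and the C4 stereocentre is destroyed later.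

**Step 13**
Reactants: 15
Product: 16 C1,C3-diol: 9α-CH2OH, C4 bearing CH(CH2OTBS)CH2OH, 7β-OTES, 8α-OTES, 8β-CH2OiVal
Conditions: 30% H2O2, KF, KHCO3, THF/MeOH, 23 °C
Reagents that add atoms: hydrogen peroxide, OO
Why: Tamao–Fleming oxidation converts the alkoxysilylmethyl group into CH2OH with retention at C9, unmasking C1.

**Step 14**
Reactants: 16
Product: 17 C1,C3-dialdehyde (C4 epimeric mixture; crude, used immediately)
Conditions: (COCl)2, DMSO, CH2Cl2, −78 °C; then Et3N, −78 → −30 °C
Reagents that add atoms: none
Why: Swern oxidation of both primary alcohols (1,5-diol) at low temperature gives the dialdehyde, and the silylated C7, C8 and C11 oxygens are untouched.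

**Step 15**
Reactants: 17
Product: 18 1-O-isovaleryl acylal with 7β-OTES, 8α-OTES and 11-OTBS, carrying the C3=C4/C5=C6 diene
Conditions: iPrCH2COCl, pyridine, DMAP (cat.), CH2Cl2, −20 → 0 °C
Reagents that add atoms: isovaleryl chloride, CC(C)CC(=O)Cl
Why: Base enolises the C3 aldehyde (C4–H) and the dienol oxygen closes onto the C1 aldehyde (hemiacetalisation) to give the conjugated enol-lactol. DMAP-catalysed O-acylation then traps it as the acylal, the C1 centre being set by convex-face acylation under anomeric control. Any C9 epimerisation funnels toward the more stable isomer, with C1 trans to C10.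

**Step 16**
Reactants: 18
Product: 19 7β,8α,11-triol with 1-OiVal and 10-OiVal
Conditions: HF·pyridine, pyridine, THF, 0 → 23 °C
Reagents that add atoms: none
Why: Buffered fluoride removes the TES and TBS ethers, and the pyridine buffering spares the esters, the acylal and the acid-labile enol ether.

**Step 17**
Reactants: 19
Product: 20 target
Conditions: Novozym 435 (immobilised Candida antarctica lipase B, a hydrolase), CH2=CHOAc, MTBE, 4 Å MS, 25 °C
Reagents that add atoms: vinyl acetate, C=COC(C)=O
Why: The lipase selectively transesterifies the unhindered primary C11–OH (irreversible, via vinyl acetate) and leaves the secondary C7–OH and tertiary C8–OH free, under neutral conditions that protect the vinylogous acetal and acylal.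

---

**Compound list**
1 | cyclopent-4-ene-1,3-dione | O=C1C=CC(=O)C1 | starting material
2 | (4R)-4-hydroxycyclopent-2-en-1-one | O=C1C=C[C@H](O)C1 | intermediate
3 | (4R)-4-(TBSO)cyclopent-2-en-1-one | O=C1C=C[C@H](O[Si](C)(C)C(C)(C)C)C1 | intermediate
4 | chloromethyl(isopropoxy)dimethylsilane | CC(C)O[Si](C)(C)CCl | starting material
5 | (3R,4R)-4-(TBSO)-2-hydroxy-3-{[isopropoxy(dimethyl)silyl]methyl}cyclopentanone (C2 epimers) | C[Si](C)(OC(C)C)C[C@H]1[C@H](O[Si](C)(C)C(C)(C)C)CC(=O)C1O | intermediate
6 | 2-O-TES ether of 5 | C[Si](C)(OC(C)C)C[C@H]1[C@H](O[Si](C)(C)C(C)(C)C)CC(=O)C1O[Si](CC)(CC)CC | intermediate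
7 | (4S)-4-{[isopropoxy(dimethyl)silyl]methyl}-5-(TESO)cyclopent-2-en-1-one (C5 epimers) | C[Si](C)(OC(C)C)C[C@H]1C=CC(=O)C1O[Si](CC)(CC)CC | intermediate
8 | (4S,5R)-5-(hydroxymethyl)-4-{[isopropoxy(dimethyl)silyl]methyl}-5-(TESO)cyclopent-2-en-1-one | C[Si](C)(OC(C)C)C[C@H]1C=CC(=O)[C@]1(O[Si](CC)(CC)CC)CO | intermediate
9 | isovalerate of 8 | C[Si](C)(OC(C)C)C[C@H]1C=CC(=O)[C@]1(O[Si](CC)(CC)CC)COC(=O)CC(C)C | intermediate
10 | 2-bromo-3-(TBSO)prop-1-ene | C=C(Br)CO[Si](C)(C)C(C)(C)C | starting material
11 | TMS enol ether of the C5-alkenylated cyclopentanone (C5 undefined) | C[Si](C)(OC(C)C)C[C@H]1C(C(=C)CO[Si](C)(C)C(C)(C)C)C=C(O[Si](C)(C)C)[C@]1(O[Si](CC)(CC)CC)COC(=O)CC(C)C | intermediate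
12 | dienone (C5=C6 enone, C4=C3H2) | C[Si](C)(OC(C)C)C[C@H]1C(C(=C)CO[Si](C)(C)C(C)(C)C)=CC(=O)[C@]1(O[Si](CC)(CC)CC)COC(=O)CC(C)C | intermediate
13 | 7β-alcohol (7S) | C[Si](C)(OC(C)C)C[C@H]1C(C(=C)CO[Si](C)(C)C(C)(C)C)=C[C@H](O)[C@]1(O[Si](CC)(CC)CC)COC(=O)CC(C)C | intermediate
14 | 7-O-TES ether of 13 | C[Si](C)(OC(C)C)C[C@H]1C(C(=C)CO[Si](C)(C)C(C)(C)C)=C[C@H](O[Si](CC)(CC)CC)[C@]1(O[Si](CC)(CC)CC)COC(=O)CC(C)C | intermediate
15 | C3-alcohol (C4 epimers) | C[Si](C)(OC(C)C)C[C@H]1C(C(CO)CO[Si](C)(C)C(C)(C)C)=C[C@H](O[Si](CC)(CC)CC)[C@]1(O[Si](CC)(CC)CC)COC(=O)CC(C)C | intermediate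
16 | C1,C3-diol (C4 epimers) | OC[C@H]1C(C(CO)CO[Si](C)(C)C(C)(C)C)=C[C@H](O[Si](CC)(CC)CC)[C@]1(O[Si](CC)(CC)CC)COC(=O)CC(C)C | intermediate
17 | C1,C3-dialdehyde (C4 epimers) | O=C[C@H]1C(C(C=O)CO[Si](C)(C)C(C)(C)C)=C[C@H](O[Si](CC)(CC)CC)[C@]1(O[Si](CC)(CC)CC)COC(=O)CC(C)C | intermediate
18 | silylated 1,10-bis(isovalerate) acylal | CC(C)(C)[Si](C)(C)OCC1=CO[C@@H](OC(=O)CC(C)C)[C@H]2C1=C[C@H](O[Si](CC)(CC)CC)[C@]2(O[Si](CC)(CC)CC)COC(=O)CC(C)C | intermediate
19 | 7,8,11-triol 1,10-bis(isovalerate) | OCC1=CO[C@@H](OC(=O)CC(C)C)[C@H]2C1=C[C@H](O)[C@]2(O)COC(=O)CC(C)C | intermediate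
20 | target | CC(=O)OCC1=CO[C@@H](OC(=O)CC(C)C)[C@H]2C1=C[C@H](O)[C@]2(O)COC(=O)CC(C)C | target

---

**Totals:** 17 steps; longest linear sequence 17 steps.

**Three steps most likely to fail**
1. **Step 10 (CBS reduction, C7 configuration).** The substrate's own bias favours the wrong face, so catalyst control must override it.
   Fallback: use substrate direction instead. Selectively remove the C8-TES (PPTS, MeOH), reduce with Me4NBH(OAc)3 so that the C8–OH delivers hydride from the α face to give 7β-OH, then re-silylate C7 and C8 with TESOTf and rejoin at 14.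
2. **Steps 14–15 (dialdehyde, cyclisation and acylation).** Risks are lactone over-oxidation, E1cB loss of the C11–OSi group, C9 epimerisation and anomer mixtures.
   Fallback: go through the lactone level instead. Oxidise 16 to the C1-acid/C3-aldehyde, close the enol lactone (Ac2O/NaOAc), then reduce with DIBAL at −78 °C and trap the aluminium lactolate in situ with isovaleric anhydride.
3. **Step 6 (quaternary C8 by enolate hydroxymethylation).** Risks are low facial selectivity and 1,2-O→O silyl migration in the lithium alkoxide.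
   Fallback: use a Mukaiyama-type hydroxymethylation. Make the silyl dienol ether (TESOTf, Et3N) and add it to aqueous formaldehyde with Yb(OTf)3, which proceeds through an open transition state anti to C9 with no alkoxide.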